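The numbers of this flask were chosen freely; the flask was simulated.

In this flask substrate and coupling partner are spent in pairs, one of each, so the leftover D, substrate minus coupling partner, stays at its charged 24.9 mM.

substrate 0.083 M; coupling partner 0.0581 M; time 2.0 d

    target ⇌ isomer of the product B (K1 = 0.14, k1 = 0.29 /min)
    crystals ⇌ target, rate k2*(cs2 - [target]) while solid is left; crystals form when [target] > cs2 (cs2 = 17 mM, k2 = 0.27 /min)
    substrate + coupling partner ⇌ target (K3 = 72 /M, k3 = 1.1 /M/min)
    substrate + coupling partner ⇌ isomer of the product A (K4 = 37 /M, k4 = 0.59 /M/min)

1. at 2.0 d, what has stopped the reaction, if anything has (forward and back rates have come level / all of the substrate has reacted / it is still moving / the coupling partner has run out first)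
2. how much target there is at 2.0 d, in percent of the substrate charged
3. how much isomer of the product A there is at 2.0 d, in percent of the substrate charged
4. amount of target if the flask were left three thousand times as long, in percent of the substrate charged

- for target the crystals are counted in
- as a solid, counted per litre of solution: crystals
- the reaction counts as stopped when no species that holds the substrate changes by six tenths of a point or more over the second half of the time
- run time (flask): 2.0 d

Call S, C and T the dissolved substrate, coupling partner and target, and K = 72 /M the equilibrium constant of the step that makes target. Dividing that step's forward rate by its back rate removes time and leaves K·S·C/T, which is one at balance. While crystals stand, T is held at the solubility s = 17 mM. So we carry Π = s/K = 236 mM^2, the ceiling product, the value of S·C at balance beside crystals; it plays the part of a solubility product.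

That step falls back with a lifetime of 65.5 min, far shorter than the 2.0 d of the run, so we reckon on balance, which is thermodynamic control. Then S − C = D and S·C = Π give C = 7.33 mM. Isomer of the product A stands at 37 /M times Π, which is 10.5% of the substrate charged, and isomer of the product B at 0.14 times s. The remaining spent pairs are target, 47.8%, of which 22.7 mM lies as crystals, so our assumption of crystals holds. Our reckoning sees no change on a longer wait.

The forecast says forward and back rates have come level, with target at 47.8%, isomer of the product A at 10.5% and 47.8% after the long wait: "Longer time changes nothing".

The simulation gives forward and back rates have come level, target 47.8%, isomer of the product A 10.5%, and 47.8% after the long wait.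

The main reason isomer of the product A stands this low in this flask is its falling back to substrate and coupling partner: with that way back taken away, it goes from 10.5% to 70.0% of the substrate charged. Dividing Π by the substrate standing at 2.00 d, 38.8% of its charge, gives coupling partner at 12.6% of its own charge, and the flask shows 13%.

In the neighbour flask with 0.050 M of substrate, coupling partner is the leftover, by 8.10 mM, and the same Π gives isomer of the product A at 17.5% and substrate at 23.7%. That neighbour computes to 17.5% and 23.7%, with crystals at 20.1%.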